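## The problem

The target is a 4-arylflavan: a (2S,4R)-7,3',4'-trihydroxyflavan (ring A fused to ring C, ring B on C2) bonded through C4 to C8' of (−)-epigallocatechin (ring D fused to ring F, ring E on C2'). Upper-unit atoms are unprimed (O1, C2, C3, C4, C4a … C8a) and lower-unit atoms are primed. C4 is a diarylmethine carbon held between C4a of ring A and C8', a ring-D carbon flanked by two oxygen-bearing carbons (C7' and C8a'). The central task is therefore to join an sp3 carbon to two electron-rich arenes, one of them doubly ortho-substituted. Of the four stereocentres, C2' and C3' (cis, both R) come ready-made in epigallocatechin and only have to be carried through. C4 (R) and C2 (S) must be created, and analysis of the descriptors shows that the two aryl groups on ring C are trans. C2' and C3' lie on the far side of ring D and cannot be relied on to control C4, so C4 needs an external chiral influence. C2 could be steered by C4, but closures under equilibrium control or by hydride delivery to a C2 cation put the two aryl groups cis, so C2 is better set on its own and bonded to O1 with defined inversion. The molecule carries eight phenols (a pyrogallol and a catechol among them) and one secondary alcohol, and it has three acid-ionisable benzylic bonds (C2–O1, C2'–O1', C4–C8'), so every oxygen must be masked and the final unmasking must be neutral. The enabling feature is that C4 is β to C2: with C2 as a ketone carbonyl bearing ring B and C3=C4 as a double bond attached to ring D, C4 becomes the electrophilic end of an enone. Ring A, with the future O1 ortho to C4a, can then be delivered to C4 as an aryl nucleophile.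

## Retrosynthesis

**20 ⇒ 19.** No skeletal bond is cut; the nine O–H bonds of target 20 are traced back to nine benzyl ethers in 19. Benzyl is preferred to methyl (no mild cleavage), to silyl (would not survive the hydroxide and organolithium steps) and to acetals (an acidic last step would endanger C4–C8' and the two benzylic ring ethers). The forward step must remove nine benzyl groups by hydrogenolysis without opening C2–O1 or C2'–O1'.

**19 ⇒ 18.** The O1–C2 bond of ring C is cut, giving phenol–carbinol 18. The neighbouring cuts are O1–C8a, which would need a halogen on ring A and a metal-catalysed etherification (kept as a reserve), and C2–aryl, which leaves C2 to substrate control under Lewis acid. Cutting O1–C2 turns C2 into an ordinary secondary benzylic alcohol whose configuration can be chosen freely. The forward closure must be an SN2 displacement with inversion, so that a 1R carbinol gives 2S, trans to the C4 aryl group.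

**18 ⇒ 17 ⇒ 16.** These are two functional-group changes. The C8a phenol is masked as an allyl ether (17), the one ether that survives aqueous hydroxide and comes off under neutral conditions beside nine benzyl ethers. Carbinol 17 is derived from ketone 16 by reagent-controlled reduction. The C2 ketone is what makes C4 an electrophilic carbon one step earlier.

**16 ⇒ 10 + 15.** The C4–C4a bond is cut, giving enone 10 (rings D, E, F and B) and arylboronic acid 15 (ring A). Of the three bonds at C4 this is the best one to make last:
- Forming C4–C8' by conjugate addition would need a boron or metal on C8' between two ortho oxygens, where transmetalation is slow and protodeboronation fast.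
- Forming C3–C4 by alkylation would pass through a diarylmethyl cation with no handle on configuration.
- Forming C4–C4a puts the hindrance on the acceptor and leaves the nucleophile with a single ortho substituent.

The cut divides the molecule into two parts of comparable size. It asks the forward reaction for 1,4-addition with catalyst-controlled facial selectivity at C4.

**10 ⇒ 6 + 8.** The C3=C4 double bond is cut by a retro-aldol condensation into aldehyde 6 and acetophenone 8. The alternative, a Heck-type union at C4–C8' from bromide 4, would require oxidative addition at a doubly ortho-substituted, electron-rich bromide. The condensation only asks for a non-enolisable aldehyde, and E geometry follows from conjugation.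

**6 ⇒ 4 ⇒ 3 ⇒ 2 ⇒ 1.** The formyl carbon is removed (via aryllithium 5 and bromide 4), then the bromine, then the benzyl groups, arriving at purchasable epigallocatechin 1 with C2' and C3' intact. Bromination is known to select the ring-D position next to the ring oxygen. Benzylation is split into a phenol-selective stage (2) and an alkoxide stage (3) so that strong base never meets a free phenol of ring E.

**15 ⇒ 13 ⇒ 12 ⇒ 11 and 8 ⇒ 7.** The C–B bond is traced to the C–Br bond of 13 (via aryllithium 14). The allyl and benzyl ethers are removed in turn to reach 4-bromoresorcinol 11, in which the bromine already marks the future C4a. The forward sequence must tell the two hydroxyls of 11 apart. Acetophenone 8 is the dibenzyl ether of purchasable 7.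

## Roads not taken

**Alternative 1:** The cut is C4'–C4a' of ring F. A hepta-O-benzyl relative of the target, A2, is traced back to aryl ether A1, in which one ring-D oxygen carries a 1-aryl-2,3-epoxypropyl group. In the forward step AuCl3 with AgOTf (trivalent gold) activates the terminal epoxide and C4a' attacks its CH2 carbon in a 6-endo Friedel–Crafts closure, forming ring F and freeing the C3' hydroxyl.
- Merits: the closure is intramolecular onto the most nucleophilic arene of the molecule, and the C3'–O bond is not touched, so C3' is carried over from the epoxide. The two ring-D hydroxyls flanking C8' are equivalent before one is etherified, so the etherification leading to A1 poses no regiochemical question.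
- Weak points: C2' and C3' would have to be built by asymmetric synthesis although epigallocatechin supplies both. The key step creates neither C4 nor C2 nor the ring A–ring D junction, all of which must already be present in A1, so the hard part needs a second solution anyway. A strong Lewis acid would meet a p-alkoxybenzylic aryl ether (C2'–O1'), a free phenol and an acid-labile 4-arylflavan.
- Comparison: the ring closure itself is kinetically safer than an intermolecular addition to a hindered enone, and that is conceded. The chosen plan sets against it that two stereocentres are bought and that its key step solves C4 and the central junction.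

**Alternative 2:** The cut removes C4–C8', C3–C4 and O1–C2 together. Aryllithium 5 of the present route, transmetalated with MgBr2 to arylmagnesium bromide A3, adds to O-Boc salicylaldehyde A4. The Boc group migrates to the new alkoxide and the carbonate is lost, unmasking an o-quinone methide. Chiral enol ether A5 traps it in a [4+2] cycloaddition to give 2-alkoxychroman A6.
- Merits: three bonds, ring C and C4 are made in one flask, and compounds 1–5 are shared with the chosen route. In bond economy up to a ring-C chroman it is clearly better than the chosen sequence.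
- Weak points: A6 is a 2,4-cis acetal and not a flavan, so ring B still has to be introduced by ionising C2 and adding an aryl nucleophile, a second stereo-determining event under substrate control. C4 is relayed from a single auxiliary through the endo approach to a quinone methide that carries the very large, itself chiral, epigallocatechin aryl group, which may reinforce or oppose the auxiliary. The trioxygenated aryl group stabilises the quinone methide and may slow or reverse the cycloaddition. The auxiliary is stoichiometric.
- Comparison: the chosen plan is about two steps longer in the upper half. Against that, each new stereocentre is set by a catalyst whose sense can be reversed by taking its enantiomer, and ring B is in place from the start.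

**Alternative 3:** The cut is the bond from C2 to ring B. BF3·OEt2 ionises 2-acetoxychroman A7 to the O1=C2 oxocarbenium ion, and potassium aryltrifluoroborate A8 adds trans to the C4 substituent to give A9, which is the same compound as 19.
- Merits: it is convergent, ring B comes last (useful for analogues), and the substrate bias points the right way (trans). One step would replace the reduction, deallylation and closure of the chosen endgame, and in that respect it is better.
- Weak points: it leaves the central problem unsolved, since A7 must already contain C4 and the ring A–ring D junction. BF3·OEt2 acting on a 4-arylchroman whose 4-aryl group is a phloroglucinol ether invites ionisation of C4–C8' and loss of H3 from the cation. The level of trans selectivity rests on conformational preference alone and cannot be corrected by a reagent.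
- Comparison: the chosen plan sets C2 by reagent control followed by inversion, and uses no Lewis acid once C4 is installed.

Key step: step 10

Assumption: the chiral diene is taken to select the face of enone 10 as it does with simple (E)-enones, which calls for the (S,S) ligand; should the sense prove opposite, the (R,R) ligand would be used with no other change.

Note on locants: in compounds 2–6 the chroman position 8 is the position called C8' in the target.

## Route

Step 1
Reactants: 1 (−)-epigallocatechin
Product: 2 5,7,3',4',5'-penta-O-benzyl-epigallocatechin [(2R,3R)-5,7-bis(benzyloxy)-2-[3,4,5-tris(benzyloxy)phenyl]chroman-3-ol]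
Conditions: BnBr (5.5 equiv), K2CO3, DMF, 0 °C to rt, argon
Reagents that add atoms: benzyl bromide, BrCc1ccccc1
Why: Williamson etherification; K2CO3 deprotonates only the five phenols, so the secondary hydroxyl stays free, and the mild base with exclusion of air keeps ring E from oxidising and C2 from epimerising.

Step 2
Reactants: 2 5,7,3',4',5'-penta-O-benzyl-epigallocatechin
Product: 3 hexa-O-benzyl-epigallocatechin [(2R,3R)-3,5,7-tris(benzyloxy)-2-[3,4,5-tris(benzyloxy)phenyl]chromane]
Conditions: NaH, BnBr, Bu4NI (cat.), THF/DMF, 0 °C to rt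
Reagents that add atoms: benzyl bromide, BrCc1ccccc1
Why: Williamson etherification of the remaining secondary alcohol through its sodium alkoxide; with every phenol capped there is no quinone methide pathway by which C2 could epimerise.

Step 3
Reactants: 3 hexa-O-benzyl-epigallocatechin
Product: 4 8-bromo-hexa-O-benzyl-epigallocatechin
Conditions: NBS (1.0 equiv), CH2Cl2, −78 °C to 0 °C, dark
Reagents that add atoms: N-bromosuccinimide, O=C1CCC(=O)N1Br
Why: Electrophilic aromatic bromination; ring D, activated by three oxygens, reacts before ring E, and in 5,7-dialkoxyflavans the position next to the ring oxygen is brominated in preference to the one crowded between two benzyloxy groups.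

Step 4
Reactants: 4 8-bromo-hexa-O-benzyl-epigallocatechin
Product: 6 hexa-O-benzyl-epigallocatechin-8-carbaldehyde, via 8-lithio-hexa-O-benzyl-epigallocatechin 5 (not isolated)
Conditions: n-BuLi, THF, −78 °C; DMF, −78 °C to 0 °C; aq NH4Cl
Reagents that add atoms: N,N-dimethylformamide, CN(C)C=O
Why: Bromine–lithium exchange and formylation of aryllithium 5 with DMF; exchange at −78 °C is faster than metalation of the benzylic ether positions, and 8-lithiated benzyl-protected flavan-3-ols are established nucleophiles.

Step 5
Reactants: 7 3',4'-dihydroxyacetophenone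
Product: 8 3',4'-bis(benzyloxy)acetophenone
Conditions: BnBr, K2CO3, DMF, 60 °C
Reagents that add atoms: benzyl bromide, BrCc1ccccc1
Why: Williamson etherification of both phenols; the methyl ketone is unaffected by carbonate.

Step 6
Reactants: 6 hexa-O-benzyl-epigallocatechin-8-carbaldehyde; 8 3',4'-bis(benzyloxy)acetophenone
Product: 10 (E)-1-[3,4-bis(benzyloxy)phenyl]-3-(hexa-O-benzyl-epigallocatechin-8-yl)prop-2-en-1-one, via the aldol adduct 9 (not isolated)
Conditions: KOH, EtOH/THF, rt
Reagents that add atoms: none
Why: Claisen–Schmidt condensation; the enolate of 8 adds to the non-enolisable aldehyde 6 and aldol 9 loses water by an E1cB pathway to the conjugated enone, for which E is the favoured geometry; 2,4,6-trialkoxybenzaldehydes are routine partners in this reaction.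

Step 7
Reactants: 11 4-bromoresorcinol
Product: 12 5-(benzyloxy)-2-bromophenol
Conditions: BnBr (1.0 equiv), K2CO3 (1.0 equiv), acetone, rt
Reagents that add atoms: benzyl bromide, BrCc1ccccc1
Why: Williamson mono-etherification; the hydroxyl para to bromine is unhindered and not hydrogen-bonded to the halogen and should be alkylated preferentially, the regioisomer and the dibenzyl ether being removed by chromatography.

Step 8
Reactants: 12 5-(benzyloxy)-2-bromophenol
Product: 13 2-(allyloxy)-4-(benzyloxy)-1-bromobenzene
Conditions: allyl bromide, K2CO3, acetone, 50 °C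
Reagents that add atoms: allyl bromide, C=CCBr
Why: Williamson etherification of the remaining, bromine-flanked phenol; this oxygen is the future O1 and receives the one group that can later be removed beside benzyl ethers.

Step 9
Reactants: 13 2-(allyloxy)-4-(benzyloxy)-1-bromobenzene
Product: 15 [2-(allyloxy)-4-(benzyloxy)phenyl]boronic acid, via [2-(allyloxy)-4-(benzyloxy)phenyl]lithium 14 (not isolated)
Conditions: B(OiPr)3, n-BuLi, THF/toluene, −78 °C; aq HCl to pH 5
Reagents that add atoms: triisopropyl borate, CC(C)OB(OC(C)C)OC(C)C; water, O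
Why: Bromine–lithium exchange with in-situ trapping by the borate ester and hydrolysis on work-up; having the borate present at −78 °C captures aryllithium 14 before it can cyclise onto or rearrange its ortho allyloxy group.

Step 10
Reactants: 10 (E)-1-[3,4-bis(benzyloxy)phenyl]-3-(hexa-O-benzyl-epigallocatechin-8-yl)prop-2-en-1-one; 15 [2-(allyloxy)-4-(benzyloxy)phenyl]boronic acid
Product: 16 (3R)-3-[2-(allyloxy)-4-(benzyloxy)phenyl]-1-[3,4-bis(benzyloxy)phenyl]-3-(hexa-O-benzyl-epigallocatechin-8-yl)propan-1-one
Conditions: [RhCl(C2H4)2]2 (2.5 mol%), (1S,4S)-2,5-diphenylbicyclo[2.2.2]octa-2,5-diene (5.5 mol%), aq KOH (0.5 equiv), 15 (2.5 equiv), 1,4-dioxane/H2O, 30–50 °C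
Reagents that add atoms: none
Why: Hayashi–Miyaura reaction, the rhodium-catalysed asymmetric 1,4-addition of an arylboronic acid to an enone, for which chalcones are standard acceptors. Hydroxide turns the chloride precatalyst into a hydroxo complex of monovalent rhodium bound to the chiral diene; transmetalation with 15 gives an aryl–rhodium species, the C3=C4 bond of 10 inserts with the aryl group going to C4, and water protonates the resulting rhodium enolate at C3 and regenerates the hydroxo complex. One skeletal bond, C4–C4a, is formed and no ring closes. The new stereocentre C4 is controlled by the ligand: the C2-symmetric diene lets the enone bind in only one way that keeps its aroyl group clear of a phenyl substituent of the ligand, and the (S,S) enantiomer is expected to expose the si face of C4, which gives the 4R configuration (3R in the name of 16). The step needs 1,4- rather than 1,2-addition, which aryl–rhodium species show intrinsically with enones, and it needs facial selectivity, which is left to the catalyst because C2' and C3' lie on the far side of ring D. These two centres make the C4 epimers diastereomers, so a minor epimer can be removed by chromatography. The two ortho oxygens twist ring D out of the enone plane, which limits its electron donation into the acceptor, and the boronic acid has only one ortho substituent, so transmetalation should outrun protodeboronation; the terminal alkene of the allyl ether is not an acceptor for the aryl–rhodium species under these conditions.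

Step 11
Reactants: 16 (3R)-3-[2-(allyloxy)-4-(benzyloxy)phenyl]-1-[3,4-bis(benzyloxy)phenyl]-3-(hexa-O-benzyl-epigallocatechin-8-yl)propan-1-one
Product: 17 (1R,3R)-3-[2-(allyloxy)-4-(benzyloxy)phenyl]-1-[3,4-bis(benzyloxy)phenyl]-3-(hexa-O-benzyl-epigallocatechin-8-yl)propan-1-ol
Conditions: (S)-2-methyl-CBS-oxazaborolidine (20 mol%), catecholborane, toluene/CH2Cl2, −78 °C to −30 °C; MeOH, aq NaOH wash
Reagents that add atoms: none
Why: Corey–Bakshi–Shibata reduction; the oxazaborolidine binds the aryl ketone with ring B as the large group and the (S) catalyst delivers hydride to give the 1R carbinol (the future C2) under reagent control; catecholborane is the hydride source because it does not hydroborate the allyl group at low temperature.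

Step 12
Reactants: 17 (1R,3R)-3-[2-(allyloxy)-4-(benzyloxy)phenyl]-1-[3,4-bis(benzyloxy)phenyl]-3-(hexa-O-benzyl-epigallocatechin-8-yl)propan-1-ol
Product: 18 (1R,3R)-3-[4-(benzyloxy)-2-hydroxyphenyl]-1-[3,4-bis(benzyloxy)phenyl]-3-(hexa-O-benzyl-epigallocatechin-8-yl)propan-1-ol
Conditions: Pd(PPh3)4 (5 mol%), morpholine, THF, rt
Reagents that add atoms: none
Why: Tsuji–Trost deallylation; zerovalent palladium ionises the aryl allyl ether to a π-allyl complex that morpholine intercepts, while benzyl ethers, the free carbinol and all stereocentres are untouched.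

Step 13
Reactants: 18 (1R,3R)-3-[4-(benzyloxy)-2-hydroxyphenyl]-1-[3,4-bis(benzyloxy)phenyl]-3-(hexa-O-benzyl-epigallocatechin-8-yl)propan-1-ol
Product: 19 (2S,4R)-7-(benzyloxy)-2-[3,4-bis(benzyloxy)phenyl]-4-(hexa-O-benzyl-epigallocatechin-8-yl)chromane
Conditions: PPh3, DIAD, toluene (high dilution), 0 °C to rt
Reagents that add atoms: none
Why: Intramolecular Mitsunobu etherification, the established way from 1-aryl-3-(2-hydroxyaryl)propan-1-ols to 2-arylchromans; the phosphine–azodicarboxylate pair activates the secondary alcohol and the phenol displaces it in a 6-exo-tet SN2 closure, so C2 is formed with inversion (1R carbinol to 2S) and ends up trans to the C4 aryl group.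

Step 14
Reactants: 19 (2S,4R)-7-(benzyloxy)-2-[3,4-bis(benzyloxy)phenyl]-4-(hexa-O-benzyl-epigallocatechin-8-yl)chromane
Product: 20 (2R,3R)-8-[(2S,4R)-2-(3,4-dihydroxyphenyl)-7-hydroxychroman-4-yl]-2-(3,4,5-trihydroxyphenyl)chromane-3,5,7-triol
Conditions: H2 (1 atm), Pd(OH)2/C, THF/MeOH, rt; filtration under argon
Reagents that add atoms: none
Why: Hydrogenolysis of the nine benzyl ethers, the standard last step for benzylated flavan-3-ols and their oligomers; under neutral conditions at atmospheric pressure the cyclic benzylic ethers C2–O1 and C2'–O1' should survive and no stereocentre is touched.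

## Compound list

1 | (−)-epigallocatechin | Oc1cc(O)c2c(c1)O[C@H](c1cc(O)c(O)c(O)c1)[C@H](O)C2 | starting material
2 | 5,7,3',4',5'-penta-O-benzyl-epigallocatechin | c1ccccc1COc1cc(OCc3ccccc3)c2c(c1)O[C@H](c1cc(OCc3ccccc3)c(OCc3ccccc3)c(OCc3ccccc3)c1)[C@H](O)C2 | intermediate
3 | hexa-O-benzyl-epigallocatechin | c1ccccc1COc1cc(OCc3ccccc3)c2c(c1)O[C@H](c1cc(OCc3ccccc3)c(OCc3ccccc3)c(OCc3ccccc3)c1)[C@H](OCc3ccccc3)C2 | intermediate
4 | 8-bromo-hexa-O-benzyl-epigallocatechin | Brc1c(OCc3ccccc3)cc(OCc3ccccc3)c2c1O[C@H](c1cc(OCc3ccccc3)c(OCc3ccccc3)c(OCc3ccccc3)c1)[C@H](OCc3ccccc3)C2 | intermediate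
5 | 8-lithio-hexa-O-benzyl-epigallocatechin | [Li]c1c(OCc3ccccc3)cc(OCc3ccccc3)c2c1O[C@H](c1cc(OCc3ccccc3)c(OCc3ccccc3)c(OCc3ccccc3)c1)[C@H](OCc3ccccc3)C2 | intermediate
6 | hexa-O-benzyl-epigallocatechin-8-carbaldehyde | O=Cc1c(OCc3ccccc3)cc(OCc3ccccc3)c2c1O[C@H](c1cc(OCc3ccccc3)c(OCc3ccccc3)c(OCc3ccccc3)c1)[C@H](OCc3ccccc3)C2 | intermediate
7 | 3',4'-dihydroxyacetophenone | CC(=O)c1ccc(O)c(O)c1 | starting material
8 | 3',4'-bis(benzyloxy)acetophenone | CC(=O)c1ccc(OCc2ccccc2)c(OCc2ccccc2)c1 | intermediate
9 | 1-[3,4-bis(benzyloxy)phenyl]-3-hydroxy-3-(hexa-O-benzyl-epigallocatechin-8-yl)propan-1-one (aldol adduct, both carbinol epimers) | O=C(c1ccc(OCc3ccccc3)c(OCc3ccccc3)c1)CC(O)c1c(OCc3ccccc3)cc(OCc3ccccc3)c2c1O[C@H](c1cc(OCc3ccccc3)c(OCc3ccccc3)c(OCc3ccccc3)c1)[C@H](OCc3ccccc3)C2 | intermediate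
10 | (E)-1-[3,4-bis(benzyloxy)phenyl]-3-(hexa-O-benzyl-epigallocatechin-8-yl)prop-2-en-1-one | O=C(c1ccc(OCc3ccccc3)c(OCc3ccccc3)c1)/C=C/c1c(OCc3ccccc3)cc(OCc3ccccc3)c2c1O[C@H](c1cc(OCc3ccccc3)c(OCc3ccccc3)c(OCc3ccccc3)c1)[C@H](OCc3ccccc3)C2 | intermediate
11 | 4-bromoresorcinol | Oc1ccc(Br)c(O)c1 | starting material
12 | 5-(benzyloxy)-2-bromophenol | Oc1cc(OCc2ccccc2)ccc1Br | intermediate
13 | 2-(allyloxy)-4-(benzyloxy)-1-bromobenzene | C=CCOc1cc(OCc2ccccc2)ccc1Br | intermediate
14 | [2-(allyloxy)-4-(benzyloxy)phenyl]lithium | [Li]c1ccc(OCc2ccccc2)cc1OCC=C | intermediate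
15 | [2-(allyloxy)-4-(benzyloxy)phenyl]boronic acid | OB(O)c1ccc(OCc2ccccc2)cc1OCC=C | intermediate
16 | (3R)-3-[2-(allyloxy)-4-(benzyloxy)phenyl]-1-[3,4-bis(benzyloxy)phenyl]-3-(hexa-O-benzyl-epigallocatechin-8-yl)propan-1-one | O=C(c1ccc(OCc3ccccc3)c(OCc3ccccc3)c1)C[C@H](c1ccc(OCc3ccccc3)cc1OCC=C)c1c(OCc3ccccc3)cc(OCc3ccccc3)c2c1O[C@H](c1cc(OCc3ccccc3)c(OCc3ccccc3)c(OCc3ccccc3)c1)[C@H](OCc3ccccc3)C2 | intermediate
17 | (1R,3R)-3-[2-(allyloxy)-4-(benzyloxy)phenyl]-1-[3,4-bis(benzyloxy)phenyl]-3-(hexa-O-benzyl-epigallocatechin-8-yl)propan-1-ol | O[C@@H](c1ccc(OCc3ccccc3)c(OCc3ccccc3)c1)C[C@H](c1ccc(OCc3ccccc3)cc1OCC=C)c1c(OCc3ccccc3)cc(OCc3ccccc3)c2c1O[C@H](c1cc(OCc3ccccc3)c(OCc3ccccc3)c(OCc3ccccc3)c1)[C@H](OCc3ccccc3)C2 | intermediate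
18 | (1R,3R)-3-[4-(benzyloxy)-2-hydroxyphenyl]-1-[3,4-bis(benzyloxy)phenyl]-3-(hexa-O-benzyl-epigallocatechin-8-yl)propan-1-ol | O[C@@H](c1ccc(OCc3ccccc3)c(OCc3ccccc3)c1)C[C@H](c1ccc(OCc3ccccc3)cc1O)c1c(OCc3ccccc3)cc(OCc3ccccc3)c2c1O[C@H](c1cc(OCc3ccccc3)c(OCc3ccccc3)c(OCc3ccccc3)c1)[C@H](OCc3ccccc3)C2 | intermediate
19 | (2S,4R)-7-(benzyloxy)-2-[3,4-bis(benzyloxy)phenyl]-4-(hexa-O-benzyl-epigallocatechin-8-yl)chromane (nona-O-benzyl target) | c1ccccc1COc1ccc2c(c1)O[C@H](c1ccc(OCc3ccccc3)c(OCc3ccccc3)c1)C[C@H]2c1c(OCc3ccccc3)cc(OCc3ccccc3)c2c1O[C@H](c1cc(OCc3ccccc3)c(OCc3ccccc3)c(OCc3ccccc3)c1)[C@H](OCc3ccccc3)C2 | intermediate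
20 | (2R,3R)-8-[(2S,4R)-2-(3,4-dihydroxyphenyl)-7-hydroxychroman-4-yl]-2-(3,4,5-trihydroxyphenyl)chromane-3,5,7-triol (CNP0211965.1) | Oc1ccc2c(c1)O[C@H](c1ccc(O)c(O)c1)C[C@H]2c1c(O)cc(O)c2c1O[C@H](c1cc(O)c(O)c(O)c1)[C@H](O)C2 | target

## Step count and risks

Total: 14 steps. Longest linear sequence: 10 steps (steps 1, 2, 3, 4, 6, 10, 11, 12, 13, 14).

**Step 10 (key step).** The insertion of a hindered enone whose β-aryl group is strongly electron-donating may be slow, which would let protodeboronation of the electron-rich boronic acid consume the nucleophile. Facial selectivity may also be insufficient if the twisted ring D or the nearby ring E disturbs the way the enone binds to the catalyst.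

The fallback replaces catalyst control by an oxazolidinone auxiliary and a more electrophilic acceptor. It sets out from aldehyde 6 and bromide 13 and comes back to the route at ketone 16.
- Horner–Wadsworth–Emmons olefination of 6 (LiCl, iPr2NEt, MeCN/THF) with diethyl {2-oxo-2-[(4S)-2-oxo-4-phenyl-1,3-oxazolidin-3-yl]ethyl}phosphonate would give (4S)-3-[(2E)-3-(hexa-O-benzyl-epigallocatechin-8-yl)prop-2-enoyl]-4-phenyl-1,3-oxazolidin-2-one F1.
- Bromide 13 and Mg turnings would give [2-(allyloxy)-4-(benzyloxy)phenyl]magnesium bromide F2.
- With CuBr·SMe2 in THF at −40 °C, F2 should add to the magnesium-chelated, syn-s-cis enoyl imide from the face away from the 4-phenyl group, giving the (3R)-adduct F3.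
- Transamination with MeNH(OMe)·HCl and AlMe3 would give the Weinreb amide F4 and release the auxiliary.
- [3,4-Bis(benzyloxy)phenyl]magnesium bromide F5, made from 4-bromo-1,2-bis(benzyloxy)benzene and Mg, would convert F4 into 16.

**Step 13.** The activated carbinol is benzylic to a 3,4-dialkoxyphenyl ring. It may ionise before the phenol attacks, which would erode the inversion at C2 or lead to elimination toward a styrene.

The fallback forms the other C–O bond of ring C, the aryl–oxygen bond O1–C8a, so that the carbinol C–O bond is never broken. It sets out from enone 10 and comes back at 19.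
- Purchasable 4-bromo-3-chlorophenol would be benzylated (BnBr, K2CO3) to 4-(benzyloxy)-1-bromo-2-chlorobenzene F6.
- Bromine–lithium exchange in the presence of B(OiPr)3 at −78 °C would give [4-(benzyloxy)-2-chlorophenyl]boronic acid F7.
- Addition of F7 to 10 under the conditions of step 10 would give the chloro ketone F8. It has the same spatial arrangement at C4 as 16 but is named 3S because chlorine raises the rank of ring A.
- Reduction with the (R)-configured CBS catalyst and BH3·SMe2 would give the (1S,3S)-carbinol F9.
- Intramolecular Buchwald–Hartwig etherification (Pd(OAc)2, 2-(di-tert-butylphosphino)-1,1'-binaphthyl, Cs2CO3, toluene, 70 °C) would close ring C with retention at C2.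

**Step 11.** The small substituent of the ketone is a CH2 group carrying a bulky diarylmethyl unit, so discrimination by the oxazaborolidine may be reduced, and the C4 centre may be mismatched with the catalyst. Adventitious hydroboration of the allyl group would also cost material.

The fallback changes the reducing system to Noyori asymmetric transfer hydrogenation (RuCl(p-cymene)[(R,R)-TsDPEN], HCO2H/Et3N, CH2Cl2). Hydride then comes from formate through a ruthenium hydride and no borane meets the alkene. It sets out from 16 and comes back at 17 and makes no new compound.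

**Step 7.** Discrimination between the two hydroxyls of 11 may be poor, since the bromine-flanked hydroxyl is the more acidic one, and over-alkylation may occur.

The fallback enforces the site selection with a bulky temporary group. It sets out from 11 and comes back at 13.
- TBSCl and imidazole in CH2Cl2 at 0 °C would silylate the unhindered hydroxyl to give 2-bromo-5-[(tert-butyldimethylsilyl)oxy]phenol F10.
- Mitsunobu allylation (allyl alcohol, PPh3, DIAD) of the remaining phenol would give [3-(allyloxy)-4-bromophenoxy](tert-butyl)dimethylsilane F11.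
- Bu4NF would cleave the silyl ether to 3-(allyloxy)-4-bromophenol F12.
- Benzylation (BnBr, K2CO3, DMF) would give 13.

## Further compounds

F1 | step 10 | (4S)-3-[(2E)-3-(hexa-O-benzyl-epigallocatechin-8-yl)prop-2-enoyl]-4-phenyl-1,3-oxazolidin-2-one | O=C1OC[C@H](c2ccccc2)N1C(=O)/C=C/c1c(OCc3ccccc3)cc(OCc3ccccc3)c2c1O[C@H](c1cc(OCc3ccccc3)c(OCc3ccccc3)c(OCc3ccccc3)c1)[C@H](OCc3ccccc3)C2
F2 | step 10 | [2-(allyloxy)-4-(benzyloxy)phenyl]magnesium bromide | Br[Mg]c1ccc(OCc2ccccc2)cc1OCC=C
F3 | step 10 | (4S)-3-[(3R)-3-[2-(allyloxy)-4-(benzyloxy)phenyl]-3-(hexa-O-benzyl-epigallocatechin-8-yl)propanoyl]-4-phenyl-1,3-oxazolidin-2-one | O=C1OC[C@H](c2ccccc2)N1C(=O)C[C@H](c1ccc(OCc3ccccc3)cc1OCC=C)c1c(OCc3ccccc3)cc(OCc3ccccc3)c2c1O[C@H](c1cc(OCc3ccccc3)c(OCc3ccccc3)c(OCc3ccccc3)c1)[C@H](OCc3ccccc3)C2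
F4 | step 10 | (3R)-3-[2-(allyloxy)-4-(benzyloxy)phenyl]-3-(hexa-O-benzyl-epigallocatechin-8-yl)-N-methoxy-N-methylpropanamide | CON(C)C(=O)C[C@H](c1ccc(OCc3ccccc3)cc1OCC=C)c1c(OCc3ccccc3)cc(OCc3ccccc3)c2c1O[C@H](c1cc(OCc3ccccc3)c(OCc3ccccc3)c(OCc3ccccc3)c1)[C@H](OCc3ccccc3)C2
F5 | step 10 | [3,4-bis(benzyloxy)phenyl]magnesium bromide | Br[Mg]c1ccc(OCc2ccccc2)c(OCc2ccccc2)c1
F6 | step 13 | 4-(benzyloxy)-1-bromo-2-chlorobenzene | Clc1cc(OCc2ccccc2)ccc1Br
F7 | step 13 | [4-(benzyloxy)-2-chlorophenyl]boronic acid | OB(O)c1ccc(OCc2ccccc2)cc1Cl
F8 | step 13 | (3S)-1-[3,4-bis(benzyloxy)phenyl]-3-[4-(benzyloxy)-2-chlorophenyl]-3-(hexa-O-benzyl-epigallocatechin-8-yl)propan-1-one | O=C(c1ccc(OCc3ccccc3)c(OCc3ccccc3)c1)C[C@H](c1ccc(OCc3ccccc3)cc1Cl)c1c(OCc3ccccc3)cc(OCc3ccccc3)c2c1O[C@H](c1cc(OCc3ccccc3)c(OCc3ccccc3)c(OCc3ccccc3)c1)[C@H](OCc3ccccc3)C2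
F9 | step 13 | (1S,3S)-1-[3,4-bis(benzyloxy)phenyl]-3-[4-(benzyloxy)-2-chlorophenyl]-3-(hexa-O-benzyl-epigallocatechin-8-yl)propan-1-ol | O[C@H](c1ccc(OCc3ccccc3)c(OCc3ccccc3)c1)C[C@H](c1ccc(OCc3ccccc3)cc1Cl)c1c(OCc3ccccc3)cc(OCc3ccccc3)c2c1O[C@H](c1cc(OCc3ccccc3)c(OCc3ccccc3)c(OCc3ccccc3)c1)[C@H](OCc3ccccc3)C2
F0 | step 11 | none | none
F10 | step 7 | 2-bromo-5-[(tert-butyldimethylsilyl)oxy]phenol | Oc1cc(O[Si](C)(C)C(C)(C)C)ccc1Br
F11 | step 7 | [3-(allyloxy)-4-bromophenoxy](tert-butyl)dimethylsilane | C=CCOc1cc(O[Si](C)(C)C(C)(C)C)ccc1Br
F12 | step 7 | 3-(allyloxy)-4-bromophenol | Oc1ccc(Br)c(OCC=C)c1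
A1 | alternative 1 | (2S,4R)-7-(benzyloxy)-2-[3,4-bis(benzyloxy)phenyl]-4-{4-(benzyloxy)-2-hydroxy-6-[(R)-[(2R)-oxiran-2-yl][3,4,5-tris(benzyloxy)phenyl]methoxy]phenyl}chromane | c1ccccc1COc1ccc2c(c1)O[C@H](c1ccc(OCc3ccccc3)c(OCc3ccccc3)c1)C[C@H]2c1c(O)cc(OCc3ccccc3)cc1O[C@H](c1cc(OCc3ccccc3)c(OCc3ccccc3)c(OCc3ccccc3)c1)[C@H]1CO1
A2 | alternative 1 | hepta-O-benzyl target with free C7' and C3' hydroxyls | c1ccccc1COc1ccc2c(c1)O[C@H](c1ccc(OCc3ccccc3)c(OCc3ccccc3)c1)C[C@H]2c1c(O)cc(OCc3ccccc3)c2c1O[C@H](c1cc(OCc3ccccc3)c(OCc3ccccc3)c(OCc3ccccc3)c1)[C@H](O)C2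
A3 | alternative 2 | (hexa-O-benzyl-epigallocatechin-8-yl)magnesium bromide | Br[Mg]c1c(OCc3ccccc3)cc(OCc3ccccc3)c2c1O[C@H](c1cc(OCc3ccccc3)c(OCc3ccccc3)c(OCc3ccccc3)c1)[C@H](OCc3ccccc3)C2
A4 | alternative 2 | 4-(benzyloxy)-2-[(tert-butoxycarbonyl)oxy]benzaldehyde | O=Cc1ccc(OCc2ccccc2)cc1OC(=O)OC(C)(C)C
A5 | alternative 2 | (1S,2R)-2-phenylcyclohexyl vinyl ether | C=CO[C@H]1CCCC[C@@H]1c1ccccc1
A6 | alternative 2 | 2,4-cis 7-(benzyloxy)-4-(hexa-O-benzyl-epigallocatechin-8-yl)-2-{[(1S,2R)-2-phenylcyclohexyl]oxy}chromane with C4 as in the target | c1ccccc1COc1ccc2c(c1)O[C@@H](O[C@H]4CCCC[C@@H]4c3ccccc3)C[C@H]2c1c(OCc3ccccc3)cc(OCc3ccccc3)c2c1O[C@H](c1cc(OCc3ccccc3)c(OCc3ccccc3)c(OCc3ccccc3)c1)[C@H](OCc3ccccc3)C2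
A7 | alternative 3 | (4R)-7-(benzyloxy)-4-(hexa-O-benzyl-epigallocatechin-8-yl)chroman-2-yl acetate (either C2 epimer) | c1ccccc1COc1ccc2c(c1)OC(OC(C)=O)C[C@H]2c1c(OCc3ccccc3)cc(OCc3ccccc3)c2c1O[C@H](c1cc(OCc3ccccc3)c(OCc3ccccc3)c(OCc3ccccc3)c1)[C@H](OCc3ccccc3)C2
A8 | alternative 3 | potassium [3,4-bis(benzyloxy)phenyl]trifluoroborate | [K+].F[B-](F)(F)c1ccc(OCc2ccccc2)c(OCc2ccccc2)c1
A9 | alternative 3 | nona-O-benzyl target (identical with 19) | c1ccccc1COc1ccc2c(c1)O[C@H](c1ccc(OCc3ccccc3)c(OCc3ccccc3)c1)C[C@H]2c1c(OCc3ccccc3)cc(OCc3ccccc3)c2c1O[C@H](c1cc(OCc3ccccc3)c(OCc3ccccc3)c(OCc3ccccc3)c1)[C@H](OCc3ccccc3)C2
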